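**Retrosynthetic overview**

- The strategy rests on the single bond between C2 of the pyranone ring (ring C) and C1' of ring B (C6 of the 2,2-dimethyl-2H-chromene). Cutting it gives two halves of similar size, each with one acid-sensitive prenyl-derived unit.
- Last disconnection: removal of a 7-O-methoxymethyl (MOM) group. Before it, a base-free palladium/copper thioether–boronic acid coupling (Liebeskind–Srogl) joins a 2-methylthiochromone to the chromen-6-ylboronic acid.
- Rings A and C half: 5-bromoresacetophenone, 4-O-MOM protection, Stille prenylation, CS2 annulation (closes pyranone ring C), S-methylation.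
- Ring B half: 4-bromophenol, 1,1-dimethylpropargyl ether, Claisen cascade (closes the chromene pyran ring), bromine–lithium exchange and borylation.
- Ring order: ring C and the chromene pyran ring are made separately before the union; the key step closes no ring. The target has no stereocenter and no stereogenic double bond.

Key step: step 8

Remark on the chemistry: the boron partner is carried as the free boronic acid and not as a pinacol ester, because base-free aryl transfer from boron mediated by a copper carboxylate is established for B(OH)2 groups and is slow for pinacol esters.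

**Route**

Step 1
Reactants: 1 1-(5-bromo-2,4-dihydroxyphenyl)ethanone
Product: 2 1-[5-bromo-2-hydroxy-4-(methoxymethoxy)phenyl]ethanone
Conditions: MOMCl (1.1 equiv), K2CO3 (1.5 equiv), acetone, 0 °C to rt
Reagents that add atoms: chloromethyl methyl ether, COCCl
Why: Williamson-type O-alkylation in which the 2-hydroxyl, held in a hydrogen bond to the acetyl carbonyl, stays unreactive under weak base, so the more acidic 4-hydroxyl para to the acetyl group should be alkylated selectively.

Step 2
Reactants: 2 1-[5-bromo-2-hydroxy-4-(methoxymethoxy)phenyl]ethanone; 3 tributyl(3-methylbut-2-enyl)stannane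
Product: 4 1-[2-hydroxy-4-(methoxymethoxy)-5-(3-methylbut-2-enyl)phenyl]ethanone
Conditions: Pd(PPh3)4 (5 mol%), DMF, 100 °C, Ar
Reagents that add atoms: none
Why: Stille cross-coupling, in which zerovalent palladium inserts into the aryl C–Br bond, the prenyl group is transferred from tin through its tin-bearing carbon and reductive elimination gives the linear prenyl arene, under neutral conditions that leave the chelated phenol, the ketone and the MOM acetal untouched.

Step 3
Reactants: 4 1-[2-hydroxy-4-(methoxymethoxy)-5-(3-methylbut-2-enyl)phenyl]ethanone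
Product: 6 4-hydroxy-7-(methoxymethoxy)-6-(3-methylbut-2-enyl)-2H-chromene-2-thione, via β-oxodithioate 5 (not isolated)
Conditions: KOtBu (3 equiv), CS2 (1.5 equiv), THF, 0 °C to rt; then cold 1 M HCl to pH 3, 0 °C, prompt extraction
Reagents that add atoms: carbon disulfide, S=C=S
Why: Dithiocarboxylation of the ketone enolate by CS2, followed by attack of the phenoxide on the dithiocarboxylate carbon with loss of hydrosulfide (6-exo-trig addition–elimination), closes ring C; this is the known conversion of 2-hydroxyacetophenones into 4-hydroxy-2H-chromene-2-thiones, and the brief cold acidification should not cleave the MOM acetal.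

Step 4
Reactants: 6 4-hydroxy-7-(methoxymethoxy)-6-(3-methylbut-2-enyl)-2H-chromene-2-thione
Product: 7 7-(methoxymethoxy)-2-(methylthio)-6-(3-methylbut-2-enyl)-4H-chromen-4-one
Conditions: MeI (1.1 equiv), K2CO3 (1.5 equiv), acetone, rt
Reagents that add atoms: iodomethane, CI
Why: SN2 alkylation of the ambident anion at its soft sulfur end, the known S-alkylation of 4-hydroxydithiocoumarins, fixes the 2-methylthio-4-pyranone tautomer.

Step 5
Reactants: 8 4-bromophenol; 9 3-chloro-3-methylbut-1-yne
Product: 10 1-bromo-4-(2-methylbut-3-yn-2-yloxy)benzene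
Conditions: K2CO3 (2 equiv), KI (cat.), CuI (cat.), acetone, reflux
Reagents that add atoms: none
Why: Copper-catalysed O-propargylation of a phenoxide by a tertiary propargylic chloride, which reacts through a copper acetylide-derived electrophile, is the standard way to aryl 1,1-dimethylpropargyl ethers.

Step 6
Reactants: 10 1-bromo-4-(2-methylbut-3-yn-2-yloxy)benzene
Product: 13 6-bromo-2,2-dimethyl-2H-chromene, via ortho-allenylphenol 11 (not isolated), via ortho-quinone methide 12 (not isolated)
Conditions: PhNEt2, 190 °C
Reagents that add atoms: none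
Why: Aryl propargyl ether Claisen rearrangement ([3,3] shift and enolisation to the allenylphenol), then a [1,5]-hydrogen shift to the ortho-quinone methide and 6π oxa-electrocyclisation, closes the 2H-pyran ring; the two ortho positions are equivalent, so one regioisomer is expected.

Step 7
Reactants: 13 6-bromo-2,2-dimethyl-2H-chromene
Product: 16 (2,2-dimethyl-2H-chromen-6-yl)boronic acid, via aryllithium 14 (not isolated), via lithium triisopropoxyborate 15 (not isolated)
Conditions: n-BuLi (1.1 equiv), THF, −78 °C; B(OiPr)3 (1.5 equiv), −78 °C to rt; 1 M HCl to pH 5–6, 0 °C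
Reagents that add atoms: triisopropyl borate, CC(C)OB(OC(C)C)OC(C)C; water, O
Why: Bromine–lithium exchange at −78 °C is much faster than any addition to the chromene alkene, the aryllithium is trapped by the borate ester as its ate complex, and mild aqueous hydrolysis releases the boronic acid (lithiation–borylation).

Step 8
Reactants: 7 7-(methoxymethoxy)-2-(methylthio)-6-(3-methylbut-2-enyl)-4H-chromen-4-one; 16 (2,2-dimethyl-2H-chromen-6-yl)boronic acid (1.5 equiv)
Product: 17 2-(2,2-dimethyl-2H-chromen-6-yl)-7-(methoxymethoxy)-6-(3-methylbut-2-enyl)-4H-chromen-4-one (7-O-MOM Kanzonol E)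
Conditions: Pd2(dba)3 (2.5 mol%), P(2-furyl)3 (15 mol%), Cu(O2CC4H3S) (monovalent copper thiophene-2-carboxylate, 2.2 equiv), degassed THF, 50 °C, Ar
Reagents that add atoms: none
Why: Liebeskind–Srogl cross-coupling: zerovalent palladium, formed from Pd2(dba)3 and the weakly donating tri(2-furyl)phosphine, inserts into the C2–S bond of 7, which is polarised as part of a vinylogous thiocarbonate and activated further by binding of sulfur to monovalent copper; the carboxylate on copper binds boron so that the aryl group of 16 passes to palladium while the thiolate leaves as copper methanethiolate, and reductive elimination from the divalent palladium diaryl forms the C2–C1' bond and returns zerovalent palladium. The closest known reaction type is the base-free, palladium-catalysed, copper-carboxylate-mediated coupling of heteroaryl methyl thioethers and vinylogous thioesters with arylboronic acids. No ring is closed and no stereocenter is formed. Only chemoselectivity is required: the C2–SMe bond is the one bond in either partner that zerovalent palladium can enter, and without added base or acid the prenyl alkene, the chromene alkene and the MOM acetal should remain intact; air is excluded so that copper does not homocouple or oxidise the boronic acid.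

Step 9
Reactants: 17 2-(2,2-dimethyl-2H-chromen-6-yl)-7-(methoxymethoxy)-6-(3-methylbut-2-enyl)-4H-chromen-4-one
Product: 18 Kanzonol E, 2-(2,2-dimethyl-2H-chromen-6-yl)-7-hydroxy-6-(3-methylbut-2-enyl)-4H-chromen-4-one
Conditions: conc. HCl (0.5 equiv), MeOH–THF 4:1, 40 °C, monitored by TLC; NaHCO3 quench
Reagents that add atoms: none
Why: Acid-catalysed acetal exchange passes the methoxymethyl group to methanol and frees the 7-hydroxyl; dilute acid, mild temperature and early quenching are chosen so that acetal cleavage outruns protonation of the prenyl and chromene alkenes.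

**Compound list**

1 | 1-(5-bromo-2,4-dihydroxyphenyl)ethanone | CC(=O)c1cc(Br)c(O)cc1O | starting material
2 | 1-[5-bromo-2-hydroxy-4-(methoxymethoxy)phenyl]ethanone | CC(=O)c1cc(Br)c(OCOC)cc1O | intermediate
3 | tributyl(3-methylbut-2-enyl)stannane | CCCC[Sn](CCCC)(CCCC)CC=C(C)C | starting material
4 | 1-[2-hydroxy-4-(methoxymethoxy)-5-(3-methylbut-2-enyl)phenyl]ethanone | CC(=O)c1cc(CC=C(C)C)c(OCOC)cc1O | intermediate
5 | 3-[2-hydroxy-4-(methoxymethoxy)-5-(3-methylbut-2-enyl)phenyl]-3-oxopropanedithioic acid (present as its potassium salt) | COCOc1cc(O)c(C(=O)CC(=S)S)cc1CC=C(C)C | intermediate (not isolated)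
6 | 4-hydroxy-7-(methoxymethoxy)-6-(3-methylbut-2-enyl)-2H-chromene-2-thione | S=c1cc(O)c2cc(CC=C(C)C)c(OCOC)cc2o1 | intermediate
7 | 7-(methoxymethoxy)-2-(methylthio)-6-(3-methylbut-2-enyl)-4H-chromen-4-one | CSc1cc(=O)c2cc(CC=C(C)C)c(OCOC)cc2o1 | intermediate
8 | 4-bromophenol | Oc1ccc(Br)cc1 | starting material
9 | 3-chloro-3-methylbut-1-yne | CC(C)(Cl)C#C | starting material
10 | 1-bromo-4-(2-methylbut-3-yn-2-yloxy)benzene | CC(C)(Oc1ccc(Br)cc1)C#C | intermediate
11 | 4-bromo-2-(3-methylbuta-1,2-dienyl)phenol | CC(C)=C=Cc1cc(Br)ccc1O | intermediate (not isolated)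
12 | (6Z)-4-bromo-6-(3-methylbut-2-enylidene)cyclohexa-2,4-dien-1-one | O=C1C=CC(Br)=C/C1=C/C=C(C)C | intermediate (not isolated)
13 | 6-bromo-2,2-dimethyl-2H-chromene | CC1(C)C=Cc2cc(Br)ccc2O1 | intermediate
14 | (2,2-dimethyl-2H-chromen-6-yl)lithium | [Li]c1ccc2OC(C)(C)C=Cc2c1 | intermediate (not isolated)
15 | lithium (2,2-dimethyl-2H-chromen-6-yl)triisopropoxyborate | [Li+].CC(C)O[B-](OC(C)C)(OC(C)C)c1ccc2OC(C)(C)C=Cc2c1 | intermediate (not isolated)
16 | (2,2-dimethyl-2H-chromen-6-yl)boronic acid | CC1(C)C=Cc2cc(B(O)O)ccc2O1 | intermediate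
17 | 2-(2,2-dimethyl-2H-chromen-6-yl)-7-(methoxymethoxy)-6-(3-methylbut-2-enyl)-4H-chromen-4-one | CC(C)=CCc1cc2c(=O)cc(-c3ccc4c(c3)C=CC(C)(C)O4)oc2cc1OCOC | intermediate
18 | Kanzonol E, 2-(2,2-dimethyl-2H-chromen-6-yl)-7-hydroxy-6-(3-methylbut-2-enyl)-4H-chromen-4-one | CC(C)=CCc1cc2c(=O)cc(-c3ccc4c(c3)C=CC(C)(C)O4)oc2cc1O | target

**Step count**

Total steps: 9. Longest linear sequence: 6 steps (steps 1, 2, 3, 4, 8 and 9, from compound 1). The boronic acid arm is steps 5, 6 and 7.

**Steps most likely to fail**

Step 8 (key coupling). Insertion of palladium into the C2–S bond may be slow, because C2 also carries the donating ring oxygen. The boronic acid may meanwhile be lost to protodeboronation or copper-mediated homocoupling before it transfers its aryl group. Fallback, by the chalcone route, setting out from compounds 13 and 4 and coming back at compound 17: bromochromene 13 is lithiated as in step 7 (aryllithium 14) and quenched with DMF to give 2,2-dimethyl-2H-chromene-6-carbaldehyde F1. Claisen–Schmidt condensation of this aldehyde with acetophenone 4 (KOH, EtOH, rt) should give (E)-3-(2,2-dimethyl-2H-chromen-6-yl)-1-[2-hydroxy-4-(methoxymethoxy)-5-(3-methylbut-2-enyl)phenyl]prop-2-en-1-one F2. Oxidative cyclisation of the chalcone (I2 cat., DMSO, 110 °C; oxa-Michael closure of ring C, then dehydrogenation) should give 17, the MOM ether keeping the 7-oxygen away from the prenyl group. Step 9 then follows unchanged.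

Step 2 (Stille prenylation). Oxidative addition into the electron-rich aryl bromide may be sluggish, and the prenyl group may be delivered through its far (γ) carbon, which would place a 1,1-dimethylallyl group on the ring. Fallback, setting out from compound 2 and coming back at compound 4: Stille coupling of 2 with allyltributylstannane (Pd(PPh3)4, DMF, 100 °C), which has no such regiochemical ambiguity, should give 1-[5-allyl-2-hydroxy-4-(methoxymethoxy)phenyl]ethanone F3. Olefin cross-metathesis of the allyl arene with excess 2-methylbut-2-ene (second-generation Grubbs catalyst, RuCl2(H2IMes)(PCy3)(=CHPh), CH2Cl2, 40 °C) should then convert the allyl group into the prenyl group of 4.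

Step 9 (MOM removal). Protonation of the prenyl alkene may lead to ring closure onto the freed 7-hydroxyl or to methanol addition, and the chromene alkene may be protonated, in competition with acetal cleavage. Fallback, setting out from compound 1 and coming back at compound 18, with the 7-oxygen carried as a fluoride-labile 2-(trimethylsilyl)ethoxymethyl (SEM) ether so that no acid is used at the end:
- Selective alkylation of 1 (SEMCl, K2CO3, acetone) should give 1-[5-bromo-2-hydroxy-4-{[2-(trimethylsilyl)ethoxy]methoxy}phenyl]ethanone F4.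
- Stille prenylation with 3 as in step 2 should give 1-[2-hydroxy-5-(3-methylbut-2-enyl)-4-{[2-(trimethylsilyl)ethoxy]methoxy}phenyl]ethanone F5.
- CS2 annulation as in step 3 should give 4-hydroxy-6-(3-methylbut-2-enyl)-7-{[2-(trimethylsilyl)ethoxy]methoxy}-2H-chromene-2-thione F6.
- S-methylation as in step 4 should give 2-(methylthio)-6-(3-methylbut-2-enyl)-7-{[2-(trimethylsilyl)ethoxy]methoxy}-4H-chromen-4-one F7.
- Coupling with boronic acid 16 under the conditions of step 8 should give 2-(2,2-dimethyl-2H-chromen-6-yl)-6-(3-methylbut-2-enyl)-7-{[2-(trimethylsilyl)ethoxy]methoxy}-4H-chromen-4-one F8.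
- Treatment with Bu4NF (THF–DMPU, 60 °C) should fragment the SEM group and give 18 after neutral work-up.

**Further compounds**

F1 | step 8 | 2,2-dimethyl-2H-chromene-6-carbaldehyde | CC1(C)C=Cc2cc(C=O)ccc2O1
F2 | step 8 | (E)-3-(2,2-dimethyl-2H-chromen-6-yl)-1-[2-hydroxy-4-(methoxymethoxy)-5-(3-methylbut-2-enyl)phenyl]prop-2-en-1-one | COCOc1cc(O)c(C(=O)/C=C/c2ccc3OC(C)(C)C=Cc3c2)cc1CC=C(C)C
F3 | step 2 | 1-[5-allyl-2-hydroxy-4-(methoxymethoxy)phenyl]ethanone | CC(=O)c1cc(CC=C)c(OCOC)cc1O
F4 | step 9 | 1-[5-bromo-2-hydroxy-4-{[2-(trimethylsilyl)ethoxy]methoxy}phenyl]ethanone | CC(=O)c1cc(Br)c(OCOCC[Si](C)(C)C)cc1O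
F5 | step 9 | 1-[2-hydroxy-5-(3-methylbut-2-enyl)-4-{[2-(trimethylsilyl)ethoxy]methoxy}phenyl]ethanone | CC(=O)c1cc(CC=C(C)C)c(OCOCC[Si](C)(C)C)cc1O
F6 | step 9 | 4-hydroxy-6-(3-methylbut-2-enyl)-7-{[2-(trimethylsilyl)ethoxy]methoxy}-2H-chromene-2-thione | S=c1cc(O)c2cc(CC=C(C)C)c(OCOCC[Si](C)(C)C)cc2o1
F7 | step 9 | 2-(methylthio)-6-(3-methylbut-2-enyl)-7-{[2-(trimethylsilyl)ethoxy]methoxy}-4H-chromen-4-one | CSc1cc(=O)c2cc(CC=C(C)C)c(OCOCC[Si](C)(C)C)cc2o1
F8 | step 9 | 2-(2,2-dimethyl-2H-chromen-6-yl)-6-(3-methylbut-2-enyl)-7-{[2-(trimethylsilyl)ethoxy]methoxy}-4H-chromen-4-one | CC(C)=CCc1cc2c(=O)cc(-c3ccc4c(c3)C=CC(C)(C)O4)oc2cc1OCOCC[Si](C)(C)C
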